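Ring A (the benzaldehyde ring: C1 CHO-bearing, C2 methyl, C3 side chain, C4 methyl, C5 H, C6 OH) is cut into two three-carbon pieces. C5–C6–C1 with the formyl carbon is an acetoacetate unit; C2–C3–C4 with both methyls is a 3-alkylpentane-2,4-dione, symmetric about C3. One TiCl4-mediated [3+3] cyclocondensation forms C1–C2 and C4–C5 and closes ring A as a salicylate, with no regiochemical question. The precursor is the trimethylsilyl enol ether of a pentane-2,4-dione carrying at C3 a two-carbon tether to a (4S)-4-methyl-1,3-dioxolan-2-one, the carbonate-masked carbinol drawn from (S)-citramalic acid. A late Heck arylation installs the E-styrene.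

Key step: step 8

Remark: the silyl enol ethers are drawn as single geometric isomers although E/Z mixtures may form; this has no consequence because these double bonds are consumed in the ring-forming step.

Remark: the carbinol carbon keeps the descriptor S from the starting acid to the target, because no bond to it is made or broken and the priority order O > former C1 branch > ring-side CH2 > CH3 holds at every stage.

Step 1
Reactants: 1 (S)-citramalic acid [(2S)-2-hydroxy-2-methylbutanedioic acid]
Product: 2 (2S)-2-methylbutane-1,2,4-triol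
Conditions: BH3·SMe2, B(OMe)3, THF, 0 °C → rt; MeOH quench, co-evaporation with MeOH
Reagents that add atoms: none
Why: Borane reduction of carboxylic acids should convert both carboxyl groups into primary alcohols, and the fully substituted carbinol carbon has no pathway for epimerisation, so the S configuration is carried over unchanged.

Step 2
Reactants: 2 (2S)-2-methylbutane-1,2,4-triol
Product: 3 (4S)-4-(2-hydroxyethyl)-4-methyl-1,3-dioxolan-2-one
Conditions: (MeO)2CO (1.2 equiv), K2CO3 (cat.), 70 °C, MeOH distilled off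
Reagents that add atoms: dimethyl carbonate, COC(=O)OC
Why: Base-catalysed transcarbonation is reversible, so the thermodynamically preferred five-membered carbonate across the 1,2-diol should predominate over the six-membered 1,3-isomer and leave the remote primary hydroxyl free.

Step 3
Reactants: 3 (4S)-4-(2-hydroxyethyl)-4-methyl-1,3-dioxolan-2-one
Product: 4 (4S)-4-(2-iodoethyl)-4-methyl-1,3-dioxolan-2-one
Conditions: I2, PPh3, imidazole, CH2Cl2, 0 °C → rt
Reagents that add atoms: iodine, II
Why: Appel-type iodination should convert the unhindered primary alcohol into the iodide by SN2 displacement at CH2 under neutral conditions that leave the cyclic carbonate untouched.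

Step 4
Reactants: 4 (4S)-4-(2-iodoethyl)-4-methyl-1,3-dioxolan-2-one; 5 pentane-2,4-dione (excess)
Product: 6 3-[2-[(4S)-4-methyl-2-oxo-1,3-dioxolan-4-yl]ethyl]pentane-2,4-dione
Conditions: K2CO3, acetone, reflux
Reagents that add atoms: none
Why: Classical C-alkylation of a 1,3-diketone enolate with a primary iodide in acetone should favour the C-alkylated product, with excess diketone suppressing dialkylation and the anhydrous carbonate base leaving the cyclic carbonate closed.

Step 5
Reactants: 6 3-[2-[(4S)-4-methyl-2-oxo-1,3-dioxolan-4-yl]ethyl]pentane-2,4-dione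
Product: 7 (3Z)-3-[2-[(4S)-4-methyl-2-oxo-1,3-dioxolan-4-yl]ethyl]-4-(trimethylsilyloxy)pent-3-en-2-one
Conditions: Me3SiCl, Et3N, pentane/CH2Cl2, rt; filtered under argon, used crude
Reagents that add atoms: chlorotrimethylsilane, C[Si](C)(C)Cl
Why: Silyl enol ether formation by O-silylation of the enolised 1,3-diketone should give the 3-silyloxy-2-en-1-one, the masked dielectrophile needed for the cyclocondensation.

Step 6
Reactants: 8 methyl acetoacetate (methyl 3-oxobutanoate)
Product: 9 methyl (2E)-3-(trimethylsilyloxy)but-2-enoate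
Conditions: Me3SiCl, Et3N, pentane, rt
Reagents that add atoms: chlorotrimethylsilane, C[Si](C)(C)Cl
Why: Soft enolisation and O-silylation of the β-keto ester (silyl enol ether formation) should give the mono-silyl enol ether.

Step 7
Reactants: 9 methyl (2E)-3-(trimethylsilyloxy)but-2-enoate
Product: 11 (1Z)-1-methoxy-1,3-bis(trimethylsilyloxy)buta-1,3-diene, via lithium dienolate 10 (not isolated)
Conditions: LiN(i-Pr)2, THF, −78 °C; then Me3SiCl, −78 °C → rt; used crude
Reagents that add atoms: chlorotrimethylsilane, C[Si](C)(C)Cl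
Why: Kinetic γ-deprotonation by the amide base should give the extended dienolate 10, which is silylated on the ester oxygen (silyl ketene acetal formation) to give the bis-silyl diene.

Step 8
Reactants: 7 (3Z)-3-[2-[(4S)-4-methyl-2-oxo-1,3-dioxolan-4-yl]ethyl]-4-(trimethylsilyloxy)pent-3-en-2-one; 11 (1Z)-1-methoxy-1,3-bis(trimethylsilyloxy)buta-1,3-diene
Product: 14 methyl 6-hydroxy-2,4-dimethyl-3-[2-[(4S)-4-methyl-2-oxo-1,3-dioxolan-4-yl]ethyl]benzoate, via open-chain enone 12 (not isolated), via cyclohexenone aldol 13 (not isolated)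
Conditions: TiCl4 (1.1–2 equiv), CH2Cl2, −78 °C → rt; aq. HCl work-up
Reagents that add atoms: none
Why: TiCl4 activates the enone carbonyl of 7, the terminal CH2 of diene 11 adds in a Mukaiyama-type vinylogous addition to the silyloxy-bearing carbon and silanolate is expelled to give the open-chain enone 12; the central carbon of its β-keto ester enolate then attacks the remaining acetyl carbonyl in an intramolecular aldol (Knoevenagel-type) closure to 13, and loss of water with enolisation aromatises the ring. The closest known reaction type is the TiCl4-mediated formal [3+3] cyclocondensation of 1,3-bis(silyloxy)buta-1,3-dienes with 3-silyloxy-2-en-1-ones to salicylates, which includes 3-alkyl-substituted cases. The single ring closes in a 6-exo-trig mode, the attacked C=O lying outside the forming ring. No stereocenter is created, and the existing (4S) centre is remote from all bond-forming events. The only selectivity needed is regiochemical, and the constitutional symmetry of the diketone unit about its alkylated carbon makes both orientations of the diene give the same salicylate, with OH and CO2Me on the two carbons that were adjacent in the acetoacetate. The tertiary C–O bond should survive because it is held in a five-membered carbonate whose ionisation is disfavoured by the neighbouring acylated CH2–O group and by the low temperature.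

Step 9
Reactants: 14 methyl 6-hydroxy-2,4-dimethyl-3-[2-[(4S)-4-methyl-2-oxo-1,3-dioxolan-4-yl]ethyl]benzoate
Product: 15 methyl 3-[(3S)-3,4-dihydroxy-3-methylbutyl]-6-hydroxy-2,4-dimethylbenzoate
Conditions: K2CO3 (cat.), MeOH, rt; aq. NH4Cl
Reagents that add atoms: none
Why: Base-catalysed methanolysis (transesterification) of the cyclic carbonate should free the 1,2-diol, while the hindered methyl salicylate can only exchange with methanol degenerately and the fully substituted carbinol carbon is not touched.

Step 10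
Reactants: 15 methyl 3-[(3S)-3,4-dihydroxy-3-methylbutyl]-6-hydroxy-2,4-dimethylbenzoate
Product: 16 methyl 2,4-dimethyl-3-[(3S)-3-methyl-3,4-bis(triethylsilyloxy)butyl]-6-(triethylsilyloxy)benzoate
Conditions: Et3SiOTf, 2,6-lutidine, CH2Cl2, −78 → 0 °C
Reagents that add atoms: triethylsilyl trifluoromethanesulfonate, CC[Si](CC)(CC)OS(=O)(=O)C(F)(F)F
Why: Silyl ether protection with the silyl triflate and a hindered pyridine base is forceful enough to cap the phenol, the primary hydroxyl and the tertiary hydroxyl in one operation.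

Step 11
Reactants: 16 methyl 2,4-dimethyl-3-[(3S)-3-methyl-3,4-bis(triethylsilyloxy)butyl]-6-(triethylsilyloxy)benzoate
Product: 18 methyl 2,4-dimethyl-3-[(3S)-3-methyl-4-oxo-3-(triethylsilyloxy)butyl]-6-(triethylsilyloxy)benzoate, via alkoxysulfonium chloride 17 (not isolated)
Conditions: (COCl)2, DMSO, CH2Cl2, −78 → −30 °C; then Et3N, −78 → 0 °C
Reagents that add atoms: none
Why: Under Swern conditions the chlorosulfonium reagent should attack only the unhindered primary silyl ether oxygen to give alkoxysulfonium 17 with loss of the silyl chloride, and Et3N then induces elimination to the aldehyde (selective oxidative desilylation of a primary triethylsilyl ether), while the aryl and tertiary silyl ethers stay in place and the quaternary α-carbon cannot epimerise.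

Step 12
Reactants: 18 methyl 2,4-dimethyl-3-[(3S)-3-methyl-4-oxo-3-(triethylsilyloxy)butyl]-6-(triethylsilyloxy)benzoate
Product: 19 methyl 2,4-dimethyl-3-[(3S)-3-methyl-3-(triethylsilyloxy)pent-4-enyl]-6-(triethylsilyloxy)benzoate
Conditions: Ph3PCH3Br, KN(SiMe3)2, THF, 0 °C; then 18, −78 → 0 °C
Reagents that add atoms: methyltriphenylphosphonium bromide, C[P+](c1ccccc1)(c1ccccc1)c1ccccc1.[Br-]
Why: Wittig methylenation with the non-stabilised ylide should convert the hindered but non-enolisable aldehyde into the terminal alkene at low temperature without harming the hindered ester or the silyl ethers.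

Step 13
Reactants: 20 2-bromobenzene-1,4-diol
Product: 21 2-bromo-1,4-bis(tert-butyldimethylsilyloxy)benzene
Conditions: t-BuMe2SiCl, imidazole, DMF, rt
Reagents that add atoms: tert-butyldimethylsilyl chloride, CC(C)(C)[Si](C)(C)Cl
Why: Standard silyl ether protection of both phenols masks the oxidation-prone hydroquinone for the palladium step and allows fluoride release at the end.

Step 14
Reactants: 19 methyl 2,4-dimethyl-3-[(3S)-3-methyl-3-(triethylsilyloxy)pent-4-enyl]-6-(triethylsilyloxy)benzoate; 21 2-bromo-1,4-bis(tert-butyldimethylsilyloxy)benzene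
Product: 22 methyl 3-[(3S,4E)-5-[2,5-bis(tert-butyldimethylsilyloxy)phenyl]-3-methyl-3-(triethylsilyloxy)pent-4-enyl]-2,4-dimethyl-6-(triethylsilyloxy)benzoate
Conditions: Pd2(dba)3 (cat.), P(t-Bu)3·HBF4 (cat.), Cy2NMe, 1,4-dioxane, 80 °C, degassed
Reagents that add atoms: none
Why: Mizoroki–Heck arylation of the monosubstituted alkene should place the aryl group on the terminal carbon, and because the allylic carbon is fully substituted the β-hydride elimination can only take the benzylic hydrogen through the less crowded syn-coplanar conformer, which should give the conjugated E-alkene without involving the S centre.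

Step 15
Reactants: 22 methyl 3-[(3S,4E)-5-[2,5-bis(tert-butyldimethylsilyloxy)phenyl]-3-methyl-3-(triethylsilyloxy)pent-4-enyl]-2,4-dimethyl-6-(triethylsilyloxy)benzoate
Product: 23 [3-[(3S,4E)-5-[2,5-bis(tert-butyldimethylsilyloxy)phenyl]-3-methyl-3-(triethylsilyloxy)pent-4-enyl]-2,4-dimethyl-6-(triethylsilyloxy)phenyl]methanol
Conditions: i-Bu2AlH, CH2Cl2, −78 → 0 °C; aq. potassium sodium tartrate
Reagents that add atoms: none
Why: Hydride reduction of the hindered methyl benzoate with the aluminium hydride should give the benzylic alcohol without affecting the silyl ethers or the styrene.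

Step 16
Reactants: 23 [3-[(3S,4E)-5-[2,5-bis(tert-butyldimethylsilyloxy)phenyl]-3-methyl-3-(triethylsilyloxy)pent-4-enyl]-2,4-dimethyl-6-(triethylsilyloxy)phenyl]methanol
Product: 24 3-[(3S,4E)-5-[2,5-bis(tert-butyldimethylsilyloxy)phenyl]-3-methyl-3-(triethylsilyloxy)pent-4-enyl]-2,4-dimethyl-6-(triethylsilyloxy)benzaldehyde
Conditions: MnO2 (activated, excess), CH2Cl2, rt
Reagents that add atoms: none
Why: Benzylic alcohol oxidation with activated MnO2 should stop at the benzaldehyde under neutral conditions that spare the silyl ethers, the alkene and the acid-sensitive tertiary allylic ether.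

Step 17
Reactants: 24 3-[(3S,4E)-5-[2,5-bis(tert-butyldimethylsilyloxy)phenyl]-3-methyl-3-(triethylsilyloxy)pent-4-enyl]-2,4-dimethyl-6-(triethylsilyloxy)benzaldehyde
Product: 25 3-[(3S,4E)-5-(2,5-dihydroxyphenyl)-3-hydroxy-3-methylpent-4-enyl]-6-hydroxy-2,4-dimethylbenzaldehyde (target)
Conditions: Bu4NF, AcOH (equimolar), THF, 0 °C → rt, argon, degassed solvents; pH 7 buffer work-up
Reagents that add atoms: none
Why: Fluoride-mediated desilylation buffered with acetic acid should remove the three aryl silyl ethers and the tertiary triethylsilyl ether without building up phenoxide or strong acid, so that neither air oxidation of the hydroquinone nor ionisation of the tertiary allylic alcohol is promoted and the S centre and E-alkene remain as set.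

Compound list
1 | (S)-citramalic acid [(2S)-2-hydroxy-2-methylbutanedioic acid] | OC(=O)C[C@](C)(O)C(=O)O | starting material
2 | (2S)-2-methylbutane-1,2,4-triol | OCC[C@](C)(O)CO | intermediate
3 | (4S)-4-(2-hydroxyethyl)-4-methyl-1,3-dioxolan-2-one | OCC[C@]1(C)OC(=O)OC1 | intermediate
4 | (4S)-4-(2-iodoethyl)-4-methyl-1,3-dioxolan-2-one | ICC[C@]1(C)OC(=O)OC1 | intermediate
5 | pentane-2,4-dione | CC(=O)CC(C)=O | starting material
6 | 3-[2-[(4S)-4-methyl-2-oxo-1,3-dioxolan-4-yl]ethyl]pentane-2,4-dione | CC(=O)C(CC[C@]1(C)OC(=O)OC1)C(C)=O | intermediate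
7 | (3Z)-3-[2-[(4S)-4-methyl-2-oxo-1,3-dioxolan-4-yl]ethyl]-4-(trimethylsilyloxy)pent-3-en-2-one | CC(=O)/C(CC[C@]1(C)OC(=O)OC1)=C(/C)O[Si](C)(C)C | intermediate
8 | methyl acetoacetate (methyl 3-oxobutanoate) | COC(=O)CC(C)=O | starting material
9 | methyl (2E)-3-(trimethylsilyloxy)but-2-enoate | COC(=O)/C=C(\C)O[Si](C)(C)C | intermediate
10 | lithium 1-methoxy-3-(trimethylsilyloxy)buta-1,3-dien-1-olate (not isolated) | C=C(O[Si](C)(C)C)/C=C(/OC)[O-].[Li+] | intermediate
11 | (1Z)-1-methoxy-1,3-bis(trimethylsilyloxy)buta-1,3-diene | C=C(O[Si](C)(C)C)/C=C(/OC)O[Si](C)(C)C | intermediate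
12 | methyl (5Z)-5-methyl-6-[2-[(4S)-4-methyl-2-oxo-1,3-dioxolan-4-yl]ethyl]-3,7-dioxooct-5-enoate (open-chain enone, drawn as the neutral keto form; not isolated) | COC(=O)CC(=O)C/C(C)=C(/CC[C@]1(C)OC(=O)OC1)C(C)=O | intermediate
13 | methyl 2-hydroxy-2,4-dimethyl-3-[2-[(4S)-4-methyl-2-oxo-1,3-dioxolan-4-yl]ethyl]-6-oxocyclohex-3-ene-1-carboxylate (cyclohexenone aldol, transient ring centres undefined; not isolated) | COC(=O)C1C(=O)CC(C)=C(CC[C@]2(C)OC(=O)OC2)C1(C)O | intermediate
14 | methyl 6-hydroxy-2,4-dimethyl-3-[2-[(4S)-4-methyl-2-oxo-1,3-dioxolan-4-yl]ethyl]benzoate | Cc1cc(O)c(C(=O)OC)c(C)c1CC[C@]2(C)OC(=O)OC2 | intermediate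
15 | methyl 3-[(3S)-3,4-dihydroxy-3-methylbutyl]-6-hydroxy-2,4-dimethylbenzoate | Cc1cc(O)c(C(=O)OC)c(C)c1CC[C@](C)(O)CO | intermediate
16 | methyl 2,4-dimethyl-3-[(3S)-3-methyl-3,4-bis(triethylsilyloxy)butyl]-6-(triethylsilyloxy)benzoate | Cc1cc(O[Si](CC)(CC)CC)c(C(=O)OC)c(C)c1CC[C@](C)(O[Si](CC)(CC)CC)CO[Si](CC)(CC)CC | intermediate
17 | [(2S)-4-[3-(methoxycarbonyl)-2,6-dimethyl-4-(triethylsilyloxy)phenyl]-2-methyl-2-(triethylsilyloxy)butoxy]dimethylsulfonium chloride (not isolated) | Cc1cc(O[Si](CC)(CC)CC)c(C(=O)OC)c(C)c1CC[C@](C)(O[Si](CC)(CC)CC)CO[S+](C)C.[Cl-] | intermediate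
18 | methyl 2,4-dimethyl-3-[(3S)-3-methyl-4-oxo-3-(triethylsilyloxy)butyl]-6-(triethylsilyloxy)benzoate | Cc1cc(O[Si](CC)(CC)CC)c(C(=O)OC)c(C)c1CC[C@](C)(O[Si](CC)(CC)CC)C=O | intermediate
19 | methyl 2,4-dimethyl-3-[(3S)-3-methyl-3-(triethylsilyloxy)pent-4-enyl]-6-(triethylsilyloxy)benzoate | Cc1cc(O[Si](CC)(CC)CC)c(C(=O)OC)c(C)c1CC[C@](C)(O[Si](CC)(CC)CC)C=C | intermediate
20 | 2-bromobenzene-1,4-diol | Oc1ccc(O)c(Br)c1 | starting material
21 | 2-bromo-1,4-bis(tert-butyldimethylsilyloxy)benzene | CC(C)(C)[Si](C)(C)Oc1ccc(O[Si](C)(C)C(C)(C)C)c(Br)c1 | intermediate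
22 | methyl 3-[(3S,4E)-5-[2,5-bis(tert-butyldimethylsilyloxy)phenyl]-3-methyl-3-(triethylsilyloxy)pent-4-enyl]-2,4-dimethyl-6-(triethylsilyloxy)benzoate | Cc1cc(O[Si](CC)(CC)CC)c(C(=O)OC)c(C)c1CC[C@](C)(O[Si](CC)(CC)CC)/C=C/c1cc(O[Si](C)(C)C(C)(C)C)ccc1O[Si](C)(C)C(C)(C)C | intermediate
23 | [3-[(3S,4E)-5-[2,5-bis(tert-butyldimethylsilyloxy)phenyl]-3-methyl-3-(triethylsilyloxy)pent-4-enyl]-2,4-dimethyl-6-(triethylsilyloxy)phenyl]methanol | Cc1cc(O[Si](CC)(CC)CC)c(CO)c(C)c1CC[C@](C)(O[Si](CC)(CC)CC)/C=C/c1cc(O[Si](C)(C)C(C)(C)C)ccc1O[Si](C)(C)C(C)(C)C | intermediate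
24 | 3-[(3S,4E)-5-[2,5-bis(tert-butyldimethylsilyloxy)phenyl]-3-methyl-3-(triethylsilyloxy)pent-4-enyl]-2,4-dimethyl-6-(triethylsilyloxy)benzaldehyde | Cc1cc(O[Si](CC)(CC)CC)c(C=O)c(C)c1CC[C@](C)(O[Si](CC)(CC)CC)/C=C/c1cc(O[Si](C)(C)C(C)(C)C)ccc1O[Si](C)(C)C(C)(C)C | intermediate
25 | 3-[(3S,4E)-5-(2,5-dihydroxyphenyl)-3-hydroxy-3-methylpent-4-enyl]-6-hydroxy-2,4-dimethylbenzaldehyde | Cc1cc(O)c(C=O)c(C)c1CC[C@](C)(O)/C=C/c1cc(O)ccc1O | target

Total step count: 17
Longest linear sequence: 14 steps (steps 1–5, 8–12, 14–17)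

Steps most likely to fail

1. Step 8. The Lewis acid may be sequestered by the carbonate carbonyl so that ring closure and aromatisation stall, or the tertiary C–O bond may ionise and the carbonate open. Fallback without Lewis acid, setting out from diketone 6: treatment with dimethyl 3-oxopentanedioate and NaOMe in MeOH should first methanolyse the carbonate in the flask to 3-[(3S)-3,4-dihydroxy-3-methylbutyl]pentane-2,4-dione F1. Double Knoevenagel-type condensation of both active methylenes onto the two ketones, with aromatisation, should then give dimethyl 5-[(3S)-3,4-dihydroxy-3-methylbutyl]-2-hydroxy-4,6-dimethylbenzene-1,3-dicarboxylate F2, in which the two esters are equivalent. Mono-saponification with aqueous NaOH (the second ester is deactivated in the dianion) should give 5-[(3S)-3,4-dihydroxy-3-methylbutyl]-2-hydroxy-3-(methoxycarbonyl)-4,6-dimethylbenzoic acid F3. Ag2CO3-catalysed protodecarboxylation of this ortho-substituted benzoic acid (AcOH, DMSO, heat) should then remove the free carboxyl. The fallback comes back to the route at diol 15, so step 9 is no longer needed.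

2. Step 14. Oxidative addition and alkene insertion may be slow with the ortho-silyloxy aryl bromide and the crowded allylic silyl ether, so that reductive debromination or silyl ether loss competes at the temperature required. Fallback with reversed coupling polarity, setting out from aldehyde 18: Takai iodo-olefination (CHI3, CrCl2, THF) should give methyl 3-[(3S,4E)-5-iodo-3-methyl-3-(triethylsilyloxy)pent-4-enyl]-2,4-dimethyl-6-(triethylsilyloxy)benzoate F4. Miyaura borylation of aryl bromide 21 (B2pin2, Pd(dppf)Cl2, KOAc, dioxane) should give 2-[2,5-bis(tert-butyldimethylsilyloxy)phenyl]-4,4,5,5-tetramethyl-1,3,2-dioxaborolane F5. Suzuki–Miyaura coupling of the two (Pd(PPh3)4, K3PO4, dioxane/water) proceeds with retention of alkene geometry and comes back to the route at 22; step 12 is then bypassed.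

3. Step 11. The activated sulfoxide may not discriminate cleanly, with partial loss of the aryl silyl ether or incomplete conversion of the primary silyl ether. Fallback that avoids any oxidation, setting out from diol 15: selective sulfonylation of the primary hydroxyl (TsCl, Bu2SnO cat., Et3N) should give methyl 6-hydroxy-3-[(3S)-3-hydroxy-3-methyl-4-(4-methylphenylsulfonyloxy)butyl]-2,4-dimethylbenzoate F6. Ring closure with K2CO3 in MeOH should give methyl 6-hydroxy-2,4-dimethyl-3-[2-[(2S)-2-methyloxiran-2-yl]ethyl]benzoate F7. One-carbon homologation of the epoxide with excess dimethylsulfonium methylide (Me3SI, n-BuLi, THF) should open the ring at CH2 and eliminate dimethyl sulfide to give methyl 6-hydroxy-3-[(3S)-3-hydroxy-3-methylpent-4-enyl]-2,4-dimethylbenzoate F8. Silylation of the phenol and the tertiary alcohol (Et3SiOTf, 2,6-lutidine) comes back to the route at 19, bypassing steps 10–12.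

Further compounds
F1 | step 8 | 3-[(3S)-3,4-dihydroxy-3-methylbutyl]pentane-2,4-dione | CC(=O)C(CC[C@](C)(O)CO)C(C)=O
F2 | step 8 | dimethyl 5-[(3S)-3,4-dihydroxy-3-methylbutyl]-2-hydroxy-4,6-dimethylbenzene-1,3-dicarboxylate | COC(=O)c1c(O)c(C(=O)OC)c(C)c(CC[C@](C)(O)CO)c1C
F3 | step 8 | 5-[(3S)-3,4-dihydroxy-3-methylbutyl]-2-hydroxy-3-(methoxycarbonyl)-4,6-dimethylbenzoic acid | OC(=O)c1c(O)c(C(=O)OC)c(C)c(CC[C@](C)(O)CO)c1C
F4 | step 14 | methyl 3-[(3S,4E)-5-iodo-3-methyl-3-(triethylsilyloxy)pent-4-enyl]-2,4-dimethyl-6-(triethylsilyloxy)benzoate | Cc1cc(O[Si](CC)(CC)CC)c(C(=O)OC)c(C)c1CC[C@](C)(O[Si](CC)(CC)CC)/C=C/I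
F5 | step 14 | 2-[2,5-bis(tert-butyldimethylsilyloxy)phenyl]-4,4,5,5-tetramethyl-1,3,2-dioxaborolane | CC(C)(C)[Si](C)(C)Oc1ccc(O[Si](C)(C)C(C)(C)C)c(c1)B1OC(C)(C)C(C)(C)O1
F6 | step 11 | methyl 6-hydroxy-3-[(3S)-3-hydroxy-3-methyl-4-(4-methylphenylsulfonyloxy)butyl]-2,4-dimethylbenzoate | Cc1cc(O)c(C(=O)OC)c(C)c1CC[C@](C)(O)COS(=O)(=O)c1ccc(C)cc1
F7 | step 11 | methyl 6-hydroxy-2,4-dimethyl-3-[2-[(2S)-2-methyloxiran-2-yl]ethyl]benzoate | Cc1cc(O)c(C(=O)OC)c(C)c1CC[C@@]1(C)CO1
F8 | step 11 | methyl 6-hydroxy-3-[(3S)-3-hydroxy-3-methylpent-4-enyl]-2,4-dimethylbenzoate | Cc1cc(O)c(C(=O)OC)c(C)c1CC[C@](C)(O)C=C
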